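## Structural features

The target is a γ-butyrolactone (ring atoms O1, C2 carbonyl, C3, C4, C5 methylene). C3 carries a hydroxyl group and a 4-hydroxy-3,5-dimethoxybenzyl group; C4 carries a 3,4-dimethoxybenzyl group. C3 (fully substituted, S) and C4 (S) are adjacent stereocentres: the two benzylic groups are trans and the C3 oxygen is cis to the C4 benzyl group. The fragile groups are the free phenol (oxidation), the tertiary α-hydroxy lactone (ring opening and retro-aldol-type cleavage in strong base) and the lactone carbonyl. Once made, the lactone is configurationally robust, since C3 has no hydrogen and C4 is not α to a carbonyl. The real difficulty is the oxygenated quaternary C3 in the right relation to C4: an oxygen electrophile offered to the enolate of a trans-dibenzyl lactone would be expected to enter anti to the C4 substituent and give the wrong C3 configuration. The key step uses the fact that C3 bears oxygen and C4 is β to the C2 carbonyl: a 3-alkoxybutenolide already contains O1, C2, C3 with its oxygen, C4 and C5, and lacks only the two benzylic C–C bonds, one made by a nucleophile at C4 and one by an electrophile at C3. Configurations were re-derived from the target (3S,4S): acceptor 8 is 5R and adduct 17 is (3S,4R,5R), which maps onto the target, so no structure needed correcting.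

## Logic of the disconnections

22 ⇒ 21. The phenolic O–CH2Ph and the C3 O–CH2Ph bonds are cut. Both acidic OH groups must be masked through the carbanion chemistry, and one hydrogenolysis removes both masks. The forward step must leave the lactone C–O and the non-benzylic C3–O bonds alone and needs a sulfur-free substrate.

21 ⇒ 20. The two C7–H bonds of the veratryl methylene are replaced by the two C–S bonds of a dithiane. This reveals the group that made C7 a carbanion. The forward step must desulfurise a crowded, fully substituted carbon.

20 ⇒ 17. The C5–H bond is replaced by the C5–O bond to the auxiliary, returning C5 to the aldehyde level and revealing the element that controls C4. The forward step must reduce only the masked aldehyde, keep C2 at the acid level, and avoid enolisation towards C4.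

17 ⇒ 8 + 10 + 14 (key). The C4–C(dithiane) bond and the C3–CH2Ar bond are cut. This removes both benzylic groups and both new stereocentres at once and leaves three simple components. The forward step needs 1,4-addition to a deactivated (captodative) alkene, then C-alkylation of a crowded enolate, each on the correct face.

8 ⇒ 7. Benzyl alcohol is added back across C3=C4 (C4–O bond). A 3-alkoxybutenolide is thus traced to a saturated 3,4-dialkoxy lactone, from which β-elimination must remove only the C4 oxygen. This replaces substitution at C3 of a 3-bromobutenolide, where an alkoxide would be expected to add to C4 first and end as the 4-alkoxy isomer.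

7 ⇒ 6 ⇒ 5. Two O–benzyl bonds, then the C3–O and C4–O bonds, are cut. The C3 oxygen is thereby introduced by oxidising the alkene of the well-known crystalline acceptor 5. The facial outcome of the dihydroxylation is irrelevant because C3 and C4 become sp2 again in 8.

5 ⇒ 2 + 3 ⇒ 1. The acetal C5–O bond is cut, then the oxidised furan is traced to 1. Chirality comes from 3; the forward acetalisation must deliver one C5 epimer, which crystallisation with acid equilibration provides.

10 ⇒ 9 and 14 ⇒ 13 ⇒ 12 ⇒ 11. These are the C–S bonds of the dithiane, and the C–Br, C–H and O–benzyl bonds of the electrophile. They are routine functional-group changes on commercial aldehydes.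

## Other disconnections considered

Alternative 1: The C4–C5 bond is cut, with O1–C5 already present in an ester. Forward, the iodomethyl ester A1 of the (S,E)-tertiary α-hydroxy styryl acid would be treated with a silane hydrogen donor and a radical initiator. The acyloxymethyl radical should close 5-exo-trig onto the styrene, and the benzylic radical would be reduced to give A2, the phenolic benzyl ether of the target.
- In favour: the ring, C5 at its final oxidation level and the veratryl methylene arise in one step, with no sulfur and no acetal to reduce. The free tertiary alcohol is tolerated. Only one hydrogenolysis follows, which is better than the three steps after the chosen key step.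
- Against: esters prefer the conformer that holds the radical carbon away from the alkene, so simple reduction of the C–I bond should compete with ring closure. C4 would be induced only by a quaternary C3 whose substituents differ little in size. A1 must first be made enantiopure by a separate construction of a tertiary α-hydroxy acid, and iodomethyl esters are labile.
- Comparison: structurally both plans build the same ring, but the chosen plan sets C3 and C4 together from one auxiliary, whereas here only C4 is set and less predictably. Mechanistically the radical route is equal or better in functional-group tolerance and worse in facial definition. In step economy it is better after the key step and worse before it.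

Alternative 2: The aryl–C7 bond and the C3–CH2(syringyl) bond are cut. Forward, the cyclopropane-fused lactone ester A3 would be opened at its cyclopropane CH2 by the aryl Grignard reagent A4 with catalytic CuI (homoconjugate addition). The malonate-type enolate would then be benzylated by 14 to give A5.
- In favour: C4 comes from a cheap enantiopure three-carbon epoxide, there is no auxiliary to cleave, C5 is a methylene from the start, and no sulfur is used. On convergence it is the equal of the chosen plan, and on the source of chirality and the absence of reduction and desulfurisation it is better.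
- Against: in A5 the quaternary C3 bears a tert-butoxycarbonyl group exactly where the oxygen must stand. Exchanging C–C for C–O with retention would need ester cleavage, conversion to a methyl ketone, a Baeyer–Villiger migration of an electron-poor quaternary carbon and acyl cleavage. The shorter path, decarboxylation and enolate hydroxylation, would bring the oxidant anti to the C4 benzyl group and so lead to the wrong C3 configuration.
- Comparison: the chosen plan has the C3–O bond in place before the quaternary centre forms and lets the carbon electrophile choose the face. Alternative 2 is better up to A5 and worse afterwards, so its overall step count is likely higher.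

Alternative 3: The C2–O1 and O1–C5 bonds are cut by excising the ring oxygen, which leads to cyclobutanone A6. Forward, a flavin-dependent oxygen-inserting enzyme working with air and a nicotinamide cofactor would insert oxygen between the carbonyl carbon and the ring CH2 to give A7, which is identical with 21.
- In favour: the product is the penultimate compound of the chosen route, so on structure the two are equal at that point. The conditions are mild, and A6 could in principle be assembled convergently by a ketene–alkene [2+2] cycloaddition. On paper the step economy is better.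
- Against: the intrinsic migratory preference favours the fully substituted, oxygen-bearing carbon, so the required regiochemistry is the abnormal one. Enzymes deliver that mainly for particular enantiomers of small fused cyclobutanones, and A6 with three aryl groups lies far outside that range. A cycloaddition route would give A6 racemic with uncertain cis/trans control, so at best half of the material is useful.
- Comparison: selectivity rests wholly on finding or engineering a catalyst, whereas the chosen plan uses substrate control with ordinary reagents. It is shorter if it works, but it cannot be planned with confidence.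

Key step: step 10

Remark on the chemistry: 2 is used as the racemic hemiacetal, and the single 5R epimer 5 is assumed to be secured by crystallisation with acid re-equilibration of the mother liquor.

## Route

Step 1
Reactants: 1 furfural
Product: 2 5-hydroxyfuran-2(5H)-one (racemic)
Conditions: O2, hν (visible), rose bengal (cat.), MeOH, 20 °C
Reagents that add atoms: dioxygen, O=O
Why: Dye-sensitised singlet-oxygen [4+2] cycloaddition to the furan followed by methanolytic fragmentation, which expels the formyl carbon as methyl formate; a standard photo-oxygenation of furfural.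

Step 2
Reactants: 2 5-hydroxyfuran-2(5H)-one; 3 l-menthol
Product: 5 (5R)-5-(l-menthyloxy)furan-2(5H)-one, via the 5S epimer 4 (not isolated)
Conditions: CSA (cat.), toluene, reflux, azeotropic removal of water; crystallisation from petroleum ether, mother liquor re-equilibrated with CSA and recrystallised
Reagents that add atoms: none
Why: Acid-catalysed acetalisation of the pseudo-acid gives both C5 epimers; the 5R epimer crystallises while the acetal centre equilibrates through the oxocarbenium ion, so the dissolved epimer 4 should be funnelled into 5 (crystallisation-driven epimerisation).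

Step 3
Reactants: 5 (5R)-5-(l-menthyloxy)furan-2(5H)-one
Product: 6 (3S,4R,5R)-3,4-dihydroxy-5-(l-menthyloxy)dihydrofuran-2(3H)-one
Conditions: OsO4 (cat.), NMO, acetone/H2O, 0 °C → rt
Reagents that add atoms: N-methylmorpholine N-oxide, C[N+]1([O-])CCOCC1; water, O
Why: Catalytic syn-dihydroxylation of the butenolide alkene, expected on the face opposite the C5 menthyloxy group; the configuration at C3 and C4 does not matter because both carbons become sp2 again in step 5.

Step 4
Reactants: 6 (3S,4R,5R)-3,4-dihydroxy-5-(l-menthyloxy)dihydrofuran-2(3H)-one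
Product: 7 (3S,4R,5R)-3,4-bis(benzyloxy)-5-(l-menthyloxy)dihydrofuran-2(3H)-one
Conditions: BnOC(=NH)CCl3, TfOH (cat.), CH2Cl2/cyclohexane, 0 °C → rt
Reagents that add atoms: benzyl 2,2,2-trichloroacetimidate, N=C(OCc1ccccc1)C(Cl)(Cl)Cl
Why: Acid-catalysed O-benzylation with the trichloroacetimidate is the usual method for base-sensitive hydroxy lactones; basic benzylation is avoided because the β-oxygenated lactone would eliminate prematurely.

Step 5
Reactants: 7 (3S,4R,5R)-3,4-bis(benzyloxy)-5-(l-menthyloxy)dihydrofuran-2(3H)-one
Product: 8 (5R)-3-(benzyloxy)-5-(l-menthyloxy)furan-2(5H)-one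
Conditions: DBU, CH2Cl2, 0 °C → rt
Reagents that add atoms: none
Why: E1cB β-elimination: removal of the only acidic hydrogen (C3–H) expels the C4 benzyloxy group, as in the known conversion of 2,3-di-O-benzyl aldonolactones into 3-benzyloxybutenolides; the C3 oxygen stays on the carbanionic carbon and C5 is not involved.

Step 6
Reactants: 9 veratraldehyde
Product: 10 2-(3,4-dimethoxyphenyl)-1,3-dithiane
Conditions: HS(CH2)3SH, BF3·OEt2 (cat.), CH2Cl2, 0 °C → rt
Reagents that add atoms: propane-1,3-dithiol, SCCCS
Why: Lewis-acid-catalysed dithioacetalisation of an aromatic aldehyde.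

Step 7
Reactants: 11 syringaldehyde
Product: 12 4-(benzyloxy)-3,5-dimethoxybenzaldehyde
Conditions: BnBr, K2CO3, DMF, 60 °C
Reagents that add atoms: benzyl bromide, BrCc1ccccc1
Why: Williamson etherification of the phenol; the benzyl group is chosen so that it leaves together with the C3 benzyl ether in the last step.

Step 8
Reactants: 12 4-(benzyloxy)-3,5-dimethoxybenzaldehyde
Product: 13 [4-(benzyloxy)-3,5-dimethoxyphenyl]methanol
Conditions: NaBH4, MeOH/THF, 0 °C; dil. HCl work-up
Reagents that add atoms: none
Why: Borohydride reduction of an aryl aldehyde to the benzylic alcohol.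

Step 9
Reactants: 13 [4-(benzyloxy)-3,5-dimethoxyphenyl]methanol
Product: 14 4-(benzyloxy)-3,5-dimethoxybenzyl bromide
Conditions: PBr3, Et2O, 0 °C
Reagents that add atoms: phosphorus tribromide, BrP(Br)Br
Why: Bromide displacement of the phosphite ester of a benzylic alcohol; the electron-rich bromide is used freshly because it solvolyses readily.

Step 10
Reactants: 10 2-(3,4-dimethoxyphenyl)-1,3-dithiane; 8 (5R)-3-(benzyloxy)-5-(l-menthyloxy)furan-2(5H)-one; 14 4-(benzyloxy)-3,5-dimethoxybenzyl bromide
Product: 17 (3S,4R,5R)-3-(benzyloxy)-3-[4-(benzyloxy)-3,5-dimethoxybenzyl]-4-[2-(3,4-dimethoxyphenyl)-1,3-dithian-2-yl]-5-(l-menthyloxy)dihydrofuran-2(3H)-one, via the lithiated dithiane 15 (not isolated), via the lithium enolate 16 (not isolated)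
Conditions: 10, n-BuLi, THF, −78 → −20 °C; 8, THF, −78 °C; then 14, DMPU, −78 → −30 °C; aq. NH4Cl
Reagents that add atoms: none
Why: Deprotonation of 10 gives the sulfur-stabilised benzylic carbanion 15, which adds in Michael fashion to C4 of 8 to form the C4–C(dithiane) bond and the tetrasubstituted lithium enolate 16; the enolate is then C-alkylated at C3 by 14, forming the C3–CH2Ar bond (three-component conjugate addition–alkylation). The closest known reaction type is the tandem addition of lithiated 2-aryl-1,3-dithianes to 5-alkoxybutenolides with a benzylic bromide quench, and alkylation of α-alkoxy lactone enolates to quaternary centres is likewise established. No ring is closed; the lactone is present throughout. C4 is set by the C5 acetal: the carbanion should approach the planar butenolide on the face opposite the menthyloxy group, giving 4R in 17. C3 is set by the new C4 substituent: the very large aryldithianyl group shields its own face of the enolate, so the benzyl group should enter trans to it and leave the benzyloxy group cis, giving 3S. The step needs 1,4-addition to win over 1,2-addition and over removal of the C5 hydrogen, which the soft, hindered, delocalised anion and the low temperature should secure even though the enol-ether oxygen makes C4 less electrophilic than in the parent butenolide. It also needs C- rather than O-alkylation at a crowded enolate carbon, for which a benzylic bromide with DMPU as lithium-solvating additive is the most favourable case.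

Step 11
Reactants: 17 (3S,4R,5R)-3-(benzyloxy)-3-[4-(benzyloxy)-3,5-dimethoxybenzyl]-4-[2-(3,4-dimethoxyphenyl)-1,3-dithian-2-yl]-5-(l-menthyloxy)dihydrofuran-2(3H)-one
Product: 20 (3S,4S)-3-(benzyloxy)-3-[4-(benzyloxy)-3,5-dimethoxybenzyl]-4-[2-(3,4-dimethoxyphenyl)-1,3-dithian-2-yl]dihydrofuran-2(3H)-one, via the formyl carboxylate 18 (not isolated), via the hydroxy carboxylate 19 (not isolated)
Conditions: NaBH4, KOH, EtOH/H2O, 0 °C → rt; then aq. HCl (pH 2), rt
Reagents that add atoms: potassium hydroxide, [K+].[OH-] (its oxygen enters the carboxylate of 18 and 19 and is shared statistically with the lactone carbonyl of 20)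
Why: Hydroxide opens the acylal-type lactone at C2, the C5 hemiacetal alkoxide collapses to the aldehyde 18 with release of menthol, and borohydride already present reduces it at once to 19; acidification then closes the γ-lactone on the unchanged C2 carboxyl (the known one-flask conversion of 5-alkoxy lactones into lactones). C3 is quaternary and C4 should be safe once the aldehyde is reduced; its descriptor changes from R to S only because the substituent priorities change.

Step 12
Reactants: 20 (3S,4S)-3-(benzyloxy)-3-[4-(benzyloxy)-3,5-dimethoxybenzyl]-4-[2-(3,4-dimethoxyphenyl)-1,3-dithian-2-yl]dihydrofuran-2(3H)-one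
Product: 21 (3S,4S)-3-(benzyloxy)-3-[4-(benzyloxy)-3,5-dimethoxybenzyl]-4-(3,4-dimethoxybenzyl)dihydrofuran-2(3H)-one
Conditions: Raney Ni (W-2), EtOH/THF, rt → 50 °C
Reagents that add atoms: none
Why: Reductive desulfurisation of a benzylic dithioacetal on hydrogen-loaded nickel replaces both C–S bonds by C–H without touching a stereocentre; any early loss of a benzyl group would be harmless because step 13 removes both.

Step 13
Reactants: 21 (3S,4S)-3-(benzyloxy)-3-[4-(benzyloxy)-3,5-dimethoxybenzyl]-4-(3,4-dimethoxybenzyl)dihydrofuran-2(3H)-one
Product: 22 (3S,4S)-4-(3,4-dimethoxybenzyl)-3-hydroxy-3-(4-hydroxy-3,5-dimethoxybenzyl)dihydrofuran-2(3H)-one (target)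
Conditions: H2 (1 atm), Pd(OH)2/C, EtOAc/EtOH, rt
Reagents that add atoms: none
Why: Catalytic hydrogenolysis cleaves the aryl benzyl ether and the tertiary alkyl benzyl ether; the lactone C5–O bond and the C3–O bond are not benzylic, so the ring and both stereocentres should be untouched.

## Compound list

1 | furfural | O=Cc1ccco1 | starting material
2 | 5-hydroxyfuran-2(5H)-one (racemic) | O=C1OC(O)C=C1 | intermediate
3 | l-menthol, (1R,2S,5R)-2-isopropyl-5-methylcyclohexanol | CC(C)[C@@H]1CC[C@@H](C)C[C@H]1O | starting material
4 | (5S)-5-(l-menthyloxy)furan-2(5H)-one | O=C1O[C@H](O[C@@H]2C[C@H](C)CC[C@H]2C(C)C)C=C1 | intermediate (not isolated)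
5 | (5R)-5-(l-menthyloxy)furan-2(5H)-one | O=C1O[C@@H](O[C@@H]2C[C@H](C)CC[C@H]2C(C)C)C=C1 | intermediate
6 | (3S,4R,5R)-3,4-dihydroxy-5-(l-menthyloxy)dihydrofuran-2(3H)-one | O=C1O[C@@H](O[C@@H]2C[C@H](C)CC[C@H]2C(C)C)[C@H](O)[C@@H]1O | intermediate
7 | (3S,4R,5R)-3,4-bis(benzyloxy)-5-(l-menthyloxy)dihydrofuran-2(3H)-one | O=C1O[C@@H](O[C@@H]2C[C@H](C)CC[C@H]2C(C)C)[C@H](OCc2ccccc2)[C@@H]1OCc1ccccc1 | intermediate
8 | (5R)-3-(benzyloxy)-5-(l-menthyloxy)furan-2(5H)-one | O=C1O[C@@H](O[C@@H]2C[C@H](C)CC[C@H]2C(C)C)C=C1OCc1ccccc1 | intermediate
9 | veratraldehyde | COc1ccc(C=O)cc1OC | starting material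
10 | 2-(3,4-dimethoxyphenyl)-1,3-dithiane | COc1ccc(C2SCCCS2)cc1OC | intermediate
11 | syringaldehyde | COc1cc(C=O)cc(OC)c1O | starting material
12 | 4-(benzyloxy)-3,5-dimethoxybenzaldehyde | COc1cc(C=O)cc(OC)c1OCc1ccccc1 | intermediate
13 | [4-(benzyloxy)-3,5-dimethoxyphenyl]methanol | COc1cc(CO)cc(OC)c1OCc1ccccc1 | intermediate
14 | 4-(benzyloxy)-3,5-dimethoxybenzyl bromide | COc1cc(CBr)cc(OC)c1OCc1ccccc1 | intermediate
15 | 2-lithio-2-(3,4-dimethoxyphenyl)-1,3-dithiane | COc1ccc(C2([Li])SCCCS2)cc1OC | intermediate (not isolated)
16 | lithium enolate of (4R,5R)-3-(benzyloxy)-4-[2-(3,4-dimethoxyphenyl)-1,3-dithian-2-yl]-5-(l-menthyloxy)dihydrofuran-2(3H)-one | COc1ccc(C2(SCCCS2)[C@H]2[C@H](O[C@@H]3C[C@H](C)CC[C@H]3C(C)C)OC(O[Li])=C2OCc2ccccc2)cc1OC | intermediate (not isolated)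
17 | (3S,4R,5R)-3-(benzyloxy)-3-[4-(benzyloxy)-3,5-dimethoxybenzyl]-4-[2-(3,4-dimethoxyphenyl)-1,3-dithian-2-yl]-5-(l-menthyloxy)dihydrofuran-2(3H)-one | COc1ccc(C2(SCCCS2)[C@H]2[C@H](O[C@@H]3C[C@H](C)CC[C@H]3C(C)C)OC(=O)[C@]2(OCc2ccccc2)Cc2cc(OC)c(OCc3ccccc3)c(OC)c2)cc1OC | intermediate
18 | potassium (2S,3R)-2-(benzyloxy)-2-[4-(benzyloxy)-3,5-dimethoxybenzyl]-3-[2-(3,4-dimethoxyphenyl)-1,3-dithian-2-yl]-4-oxobutanoate | COc1ccc(C2(SCCCS2)[C@@H](C=O)[C@@](OCc2ccccc2)(Cc2cc(OC)c(OCc3ccccc3)c(OC)c2)C(=O)[O-])cc1OC.[K+] | intermediate (not isolated)
19 | potassium (2S,3S)-2-(benzyloxy)-2-[4-(benzyloxy)-3,5-dimethoxybenzyl]-3-[2-(3,4-dimethoxyphenyl)-1,3-dithian-2-yl]-4-hydroxybutanoate | COc1ccc(C2(SCCCS2)[C@@H](CO)[C@@](OCc2ccccc2)(Cc2cc(OC)c(OCc3ccccc3)c(OC)c2)C(=O)[O-])cc1OC.[K+] | intermediate (not isolated)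
20 | (3S,4S)-3-(benzyloxy)-3-[4-(benzyloxy)-3,5-dimethoxybenzyl]-4-[2-(3,4-dimethoxyphenyl)-1,3-dithian-2-yl]dihydrofuran-2(3H)-one | COc1ccc(C2(SCCCS2)[C@H]2COC(=O)[C@]2(OCc2ccccc2)Cc2cc(OC)c(OCc3ccccc3)c(OC)c2)cc1OC | intermediate
21 | (3S,4S)-3-(benzyloxy)-3-[4-(benzyloxy)-3,5-dimethoxybenzyl]-4-(3,4-dimethoxybenzyl)dihydrofuran-2(3H)-one | COc1ccc(C[C@H]2COC(=O)[C@]2(OCc2ccccc2)Cc2cc(OC)c(OCc3ccccc3)c(OC)c2)cc1OC | intermediate
22 | (3S,4S)-4-(3,4-dimethoxybenzyl)-3-hydroxy-3-(4-hydroxy-3,5-dimethoxybenzyl)dihydrofuran-2(3H)-one | COc1ccc(C[C@H]2COC(=O)[C@]2(O)Cc2cc(OC)c(O)c(OC)c2)cc1OC | target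

## Step count and risk

Total: 13 steps. Longest linear sequence: 9 steps (steps 1–5 and 10–13, from 1 to 22). The branches are step 6 (one step) and steps 7–9 (three steps).

Least certain steps:

**Step 10 (key step).** The most likely failure is that 15 acts as a base and removes the C5 hydrogen of 8, which would aromatise the ring to a furanolate and destroy the C5 stereocentre, because the enol-ether oxygen lowers the electrophilicity of C4. Attack at the lactone carbonyl, or failure of the crowded enolate 16 to alkylate before quench, are secondary risks. The fallback moves the oxygenation to after the conjugate addition; it sets out from 5 and 10 and comes back at 17. Anion 15 is added to the parent butenolide 5, the precedented and more electrophilic acceptor. The enolate is oxidised in the same flask with (camphorsulfonyl)oxaziridine to (3R,4R,5R)-4-[2-(3,4-dimethoxyphenyl)-1,3-dithian-2-yl]-3-hydroxy-5-(l-menthyloxy)dihydrofuran-2(3H)-one F1. The hydroxyl is benzylated with benzyl trichloroacetimidate and catalytic TfOH to the 3-benzyloxy lactone F2. LiHMDS in THF at −78 °C then regenerates enolate 16, which is alkylated with 14 to give 17. The C3 configuration of F1 and F2 is immaterial because it is erased on enolisation.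

**Step 5.** The risk is epimerisation at C5 of 8 through γ-deprotonation by DBU (loss of the acetal configuration by way of the furanolate), or sluggish departure of the poor benzyloxy leaving group. The fallback uses a better leaving group and a weaker base; it sets out from 6 and comes back at 8, bypassing step 4. Diol 6 with Ac2O, Et3N and DMAP should give (3S,4R,5R)-3,4-diacetoxy-5-(l-menthyloxy)dihydrofuran-2(3H)-one F3, which should lose acetic acid in the same flask to the enol acetate (5R)-3-acetoxy-5-(l-menthyloxy)furan-2(5H)-one F4. Hydrazinolysis of the enol ester (N2H4·AcOH, DMF, 0 °C) would free the enol (5R)-3-hydroxy-5-(l-menthyloxy)furan-2(5H)-one F5. O-Benzylation with BnBr and K2CO3 in acetone gives 8.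

**Step 11.** The risk is enolisation of the transient aldehyde 18 in alkali, leading to β-elimination of the C3 benzyloxy group or epimerisation at C4. It is aggravated if opening of the hindered lactone is slow and the exposure to hydroxide long. The fallback unmasks the aldehyde under acid and reduces without added hydroxide; it sets out from 17 and comes back at 20. Aqueous TFA in THF hydrolyses the menthyl acetal to the lactol (3S,4R)-3-(benzyloxy)-3-[4-(benzyloxy)-3,5-dimethoxybenzyl]-4-[2-(3,4-dimethoxyphenyl)-1,3-dithian-2-yl]-5-hydroxydihydrofuran-2(3H)-one F6 (both C5 epimers). NaBH4 in MeOH/THF at 0 °C reduces its ring-opened aldehyde tautomer, as pseudo-acids are reduced, and acidic work-up relactonises to 20.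

**Step 12.** The risk is incomplete C–S hydrogenolysis at the crowded, fully substituted dithiane carbon, or sulfur carried over to poison step 13. The fallback goes through the ketone; it sets out from 20 and comes back at 22. Hydrolysis of the dithiane with MeI and CaCO3 in aqueous MeCN gives the aryl ketone (3S,4S)-3-(benzyloxy)-3-[4-(benzyloxy)-3,5-dimethoxybenzyl]-4-(3,4-dimethoxybenzoyl)dihydrofuran-2(3H)-one F7. Hydrogenation over Pd/C in AcOH with a trace of HClO4 should reduce the electron-rich benzylic ketone to the methylene and cleave both benzyl ethers in one operation, giving 22. C4, now α to a ketone, must be kept away from base on this path.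

## Further compounds

F1 | step 10 | (3R,4R,5R)-4-[2-(3,4-dimethoxyphenyl)-1,3-dithian-2-yl]-3-hydroxy-5-(l-menthyloxy)dihydrofuran-2(3H)-one | COc1ccc(C2(SCCCS2)[C@H]2[C@H](O[C@@H]3C[C@H](C)CC[C@H]3C(C)C)OC(=O)[C@@H]2O)cc1OC
F2 | step 10 | (3R,4R,5R)-3-(benzyloxy)-4-[2-(3,4-dimethoxyphenyl)-1,3-dithian-2-yl]-5-(l-menthyloxy)dihydrofuran-2(3H)-one | COc1ccc(C2(SCCCS2)[C@H]2[C@H](O[C@@H]3C[C@H](C)CC[C@H]3C(C)C)OC(=O)[C@@H]2OCc2ccccc2)cc1OC
F3 | step 5 | (3S,4R,5R)-3,4-diacetoxy-5-(l-menthyloxy)dihydrofuran-2(3H)-one | O=C1O[C@@H](O[C@@H]2C[C@H](C)CC[C@H]2C(C)C)[C@H](OC(C)=O)[C@@H]1OC(C)=O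
F4 | step 5 | (5R)-3-acetoxy-5-(l-menthyloxy)furan-2(5H)-one | O=C1O[C@@H](O[C@@H]2C[C@H](C)CC[C@H]2C(C)C)C=C1OC(C)=O
F5 | step 5 | (5R)-3-hydroxy-5-(l-menthyloxy)furan-2(5H)-one | O=C1O[C@@H](O[C@@H]2C[C@H](C)CC[C@H]2C(C)C)C=C1O
F6 | step 11 | (3S,4R)-3-(benzyloxy)-3-[4-(benzyloxy)-3,5-dimethoxybenzyl]-4-[2-(3,4-dimethoxyphenyl)-1,3-dithian-2-yl]-5-hydroxydihydrofuran-2(3H)-one (C5 epimers) | COc1ccc(C2(SCCCS2)[C@H]2C(O)OC(=O)[C@]2(OCc2ccccc2)Cc2cc(OC)c(OCc3ccccc3)c(OC)c2)cc1OC
F7 | step 12 | (3S,4S)-3-(benzyloxy)-3-[4-(benzyloxy)-3,5-dimethoxybenzyl]-4-(3,4-dimethoxybenzoyl)dihydrofuran-2(3H)-one | COc1ccc(C(=O)[C@H]2COC(=O)[C@]2(OCc2ccccc2)Cc2cc(OC)c(OCc3ccccc3)c(OC)c2)cc1OC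
A1 | alternative 1 | iodomethyl (S,E)-2-[4-(benzyloxy)-3,5-dimethoxybenzyl]-4-(3,4-dimethoxyphenyl)-2-hydroxybut-3-enoate | ICOC(=O)[C@](O)(Cc1cc(OC)c(OCc2ccccc2)c(OC)c1)/C=C/c1ccc(OC)c(OC)c1
A2 | alternative 1 | (3S,4S)-3-[4-(benzyloxy)-3,5-dimethoxybenzyl]-4-(3,4-dimethoxybenzyl)-3-hydroxydihydrofuran-2(3H)-one | COc1ccc(C[C@H]2COC(=O)[C@]2(O)Cc2cc(OC)c(OCc3ccccc3)c(OC)c2)cc1OC
A3 | alternative 2 | tert-butyl (1R,5R)-2-oxo-3-oxabicyclo[3.1.0]hexane-1-carboxylate | O=C1OC[C@@H]2C[C@]12C(=O)OC(C)(C)C
A4 | alternative 2 | 3,4-dimethoxyphenylmagnesium bromide | COc1ccc([Mg]Br)cc1OC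
A5 | alternative 2 | tert-butyl 3-[4-(benzyloxy)-3,5-dimethoxybenzyl]-4-(3,4-dimethoxybenzyl)-2-oxotetrahydrofuran-3-carboxylate (benzyl groups trans) | COc1ccc(C[C@H]2COC(=O)[C@]2(C(=O)OC(C)(C)C)Cc2cc(OC)c(OCc3ccccc3)c(OC)c2)cc1OC
A6 | alternative 3 | (2S,3S)-2-(benzyloxy)-2-[4-(benzyloxy)-3,5-dimethoxybenzyl]-3-(3,4-dimethoxybenzyl)cyclobutan-1-one | O=C1C[C@H](Cc2ccc(OC)c(OC)c2)[C@@]1(OCc1ccccc1)Cc1cc(OC)c(OCc2ccccc2)c(OC)c1
A7 | alternative 3 | (3S,4S)-3-(benzyloxy)-3-[4-(benzyloxy)-3,5-dimethoxybenzyl]-4-(3,4-dimethoxybenzyl)dihydrofuran-2(3H)-one | COc1ccc(C[C@H]2COC(=O)[C@]2(OCc2ccccc2)Cc2cc(OC)c(OCc3ccccc3)c(OC)c2)cc1OC
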